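**Retrosynthetic overview**
1. 16 ⇒ 12: both benzoates (O5, O7) go on last while O6 is masked as an acetal. C7 is carried as a methyl ester on C1.
2. 12 ⇒ 10: the C1=C2 bond arises by loss of PhSO2H across C1–C2 of a cyclohex-3-ene that already holds C3=C4, O5 and O6.
3. 10 ⇒ 7 + 8: the route rests on ring carbon C1, which bears C7 and is bonded both to allylic C2 and to carbinol C6. C1 therefore enters as the doubly nucleophilic CH2 of a sulfonylacetate that joins the allylic bromide (C2) and the aldehyde (C6) of a C2–C6 chain.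
4. 7 ⇒ 4 ⇒ 1: the chain is an opened (R)-3-silyloxy-3,6-dihydro-2H-pyran made from di-O-acetyl-L-arabinal. The pyran ring hands on the Z C3=C4 alkene and the C5 stereocentre.
5. Ring order: the pyran ring of 1 is opened in step 4. The only ring of the target, the six-membered carbocycle, is closed in step 6.

Key step: step 6

Assumption: carbocycles are numbered as in the target (C1 bears C7, C5 the secondary benzoate, C6 the free hydroxyl), and 3,4-di-O-acetyl-L-arabinal is taken as a catalogue glycal.

**Step 1**
Reactants: 1 3,4-di-O-acetyl-L-arabinal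
Product: 2 (3R)-3,6-dihydro-2H-pyran-3-yl acetate
Conditions: Et3SiH (1.5 equiv), BF3·OEt2 (0.3 equiv), CH2Cl2, 0 °C
Reagents that add atoms: none
Why: Reductive Ferrier rearrangement, in which BF3 ionises the allylic C3 acetate, the silane delivers hydride to C1 of the allyloxocarbenium ion, the double bond moves to C2=C3 inside the ring (hence cis), and the C4 acetate carbon, the future C5, is not touched.

**Step 2**
Reactants: 2 (3R)-3,6-dihydro-2H-pyran-3-yl acetate
Product: 3 (3R)-3,6-dihydro-2H-pyran-3-ol
Conditions: K2CO3 (0.1 equiv), MeOH, 0 °C → rt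
Reagents that add atoms: none
Why: Zemplén-type base-catalysed transesterification removes the acetate without touching the stereocentre or the ring alkene.

**Step 3**
Reactants: 3 (3R)-3,6-dihydro-2H-pyran-3-ol
Product: 4 (3R)-3-[(triisopropylsilyl)oxy]-3,6-dihydro-2H-pyran
Conditions: iPr3SiOTf, 2,6-lutidine, CH2Cl2, 0 °C
Reagents that add atoms: triisopropylsilyl trifluoromethanesulfonate, CC(C)[Si](C(C)C)(C(C)C)OS(=O)(=O)C(F)(F)F
Why: Standard silylation of a secondary allylic alcohol with a silyl triflate and a hindered pyridine base, the bulky silyl group being chosen to survive the boron halide of step 4 and to shield C5–H in steps 5 and 6.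

**Step 4**
Reactants: 4 (3R)-3-[(triisopropylsilyl)oxy]-3,6-dihydro-2H-pyran
Product: 6 (2R,3Z)-5-bromo-2-[(triisopropylsilyl)oxy]pent-3-en-1-ol, via O-dimethylboryl ether 5 (not isolated)
Conditions: Me2BBr (1.3 equiv), Et3N (0.1 equiv), CH2Cl2, −78 → 0 °C; then aq NaHCO3
Reagents that add atoms: bromodimethylborane, CB(C)Br
Why: Dialkylboron bromide cleavage of a cyclic ether, in which boron binds the open ring oxygen rather than the shielded silyl ether oxygen and bromide attacks by SN2 at the primary allylic carbon rather than at the CH2 next to the silyloxy carbon, so the ring alkene is released as the Z-allylic bromide and the other terminus as the primary alcohol.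

**Step 5**
Reactants: 6 (2R,3Z)-5-bromo-2-[(triisopropylsilyl)oxy]pent-3-en-1-ol
Product: 7 (2R,3Z)-5-bromo-2-[(triisopropylsilyl)oxy]pent-3-enal
Conditions: Dess–Martin periodinane, CH2Cl2, 0 °C → rt; used crude at once
Reagents that add atoms: none
Why: Dess–Martin oxidation runs under neutral, non-nucleophilic conditions, so the allylic bromide is left alone and the α-silyloxy aldehyde is neither epimerised nor moved into conjugation.

**Step 6**
Reactants: 7 (2R,3Z)-5-bromo-2-[(triisopropylsilyl)oxy]pent-3-enal; 8 methyl 2-(phenylsulfonyl)acetate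
Product: 10 methyl (5R,6S)-6-hydroxy-1-(phenylsulfonyl)-5-[(triisopropylsilyl)oxy]cyclohex-3-ene-1-carboxylate (trans C5/C6, C1 epimers), via open-chain C-alkylated aldehyde 9 (not isolated)
Conditions: 8 (1.1 equiv), powdered K2CO3 (2.5 equiv), MeCN (0.05 M), 0 °C → rt, slow addition of 7
Reagents that add atoms: none
Why: Proposed new method: carbonate deprotonates 8 to a soft, weakly basic carbanion that displaces the primary allylic bromide of 7 by SN2 (bond C1–C2) to give 9, and the still acidic C1–H of 9 is removed in turn so that the stabilised carbanion adds to the C6 aldehyde (bond C1–C6); if the reversible intermolecular aldol came first, the adduct would re-form its carbanion and close by C-alkylation, so both orders lead to 10. The closest known reactions are the K2CO3 alkylation of arylsulfonylacetates with allylic halides, the intramolecular aldol of such anions, and the stepwise malonate or phosphonoacetate [5+1] carbocyclisations of halo aldehydes, and only their merger in one flask on an α-silyloxy β,γ-unsaturated aldehyde is new. The single ring, the six-membered carbocycle, closes by a 6-(enolexo)-exo-trig aldol, which the Z alkene favours by holding C2 and C6 on the same side, so that cyclisation should outrun a second alkylation. C6 is set under thermodynamic control by the C5 stereocentre: the aldol is reversible under carbonate, the OTIPS group stays pseudo-equatorial because a pseudo-axial one would be syn-axial to a substituent on quaternary C1, and the C6 hydroxyl should settle equatorial, trans to O5, where it can bind through hydrogen or K+ to both the sulfonyl and the ester oxygen, while C1 forms as an epimer mixture that is erased in step 8. The step needs alkylation to beat enolisation of 7 (epimerisation at C5 or 1,4-loss of HBr), and this is secured by the low basicity of the nucleophile, by the bulk of the silyl group, and by allylic 1,3-strain across the Z alkene, which keeps C5–H in the alkene plane and out of overlap with the π system. SN2 over SN2' follows from the unhindered primary terminus and the crowding at C4 next to C5.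

**Step 7**
Reactants: 10 methyl (5R,6S)-6-hydroxy-1-(phenylsulfonyl)-5-[(triisopropylsilyl)oxy]cyclohex-3-ene-1-carboxylate
Product: 11 methyl (5R,6S)-6-(1-ethoxyethoxy)-1-(phenylsulfonyl)-5-[(triisopropylsilyl)oxy]cyclohex-3-ene-1-carboxylate (mixture at C1 and at the acetal carbon)
Conditions: ethyl vinyl ether (10 equiv), pyridinium p-toluenesulfonate (0.1 equiv), CH2Cl2, rt
Reagents that add atoms: ethyl vinyl ether, C=COCC
Why: Acid-catalysed addition of the alcohol to an enol ether (acetal protection) avoids base and hence retro-aldol, copes with a hindered alcohol, and gives a group that stands DBU, iBu2AlH, fluoride and acylation yet leaves under very mild acid.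

**Step 8**
Reactants: 11 methyl (5R,6S)-6-(1-ethoxyethoxy)-1-(phenylsulfonyl)-5-[(triisopropylsilyl)oxy]cyclohex-3-ene-1-carboxylate
Product: 12 methyl (5R,6R)-6-(1-ethoxyethoxy)-5-[(triisopropylsilyl)oxy]cyclohexa-1,3-diene-1-carboxylate
Conditions: DBU (3 equiv), PhMe, rt → 60 °C
Reagents that add atoms: none
Why: Base-induced 1,2-elimination of benzenesulfinic acid (dehydrosulfonylation) from a fully substituted α-sulfonyl ester, in which DBU takes the allylic C2–H rather than the oxygen-deactivated C6–H, strain at crowded C1 is relieved, the new C1=C2 bond is conjugated with the ester and with C3=C4, both C1 epimers converge on one diene, and the acetal at O6 rules out retro-aldol.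

**Step 9**
Reactants: 12 methyl (5R,6R)-6-(1-ethoxyethoxy)-5-[(triisopropylsilyl)oxy]cyclohexa-1,3-diene-1-carboxylate
Product: 13 {(5R,6R)-6-(1-ethoxyethoxy)-5-[(triisopropylsilyl)oxy]cyclohexa-1,3-dien-1-yl}methanol
Conditions: iBu2AlH (2.5 equiv), CH2Cl2, −78 → −20 °C; aq potassium sodium tartrate
Reagents that add atoms: none
Why: 1,2-Reduction of a conjugated ester with iBu2AlH gives the primary allylic alcohol at C7, while silyl ether, acetal and diene are inert at low temperature.

**Step 10**
Reactants: 13 {(5R,6R)-6-(1-ethoxyethoxy)-5-[(triisopropylsilyl)oxy]cyclohexa-1,3-dien-1-yl}methanol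
Product: 14 [(5R,6R)-6-(1-ethoxyethoxy)-5-hydroxycyclohexa-1,3-dien-1-yl]methanol
Conditions: Bu4NF (1.2 equiv), THF, 0 °C → rt
Reagents that add atoms: none
Why: Fluoride-induced desilylation frees O5 while the acetal at O6 is inert to fluoride, and no ester is yet present that could migrate.

**Step 11**
Reactants: 14 [(5R,6R)-6-(1-ethoxyethoxy)-5-hydroxycyclohexa-1,3-dien-1-yl]methanol
Product: 15 [(5R,6R)-5-(benzoyloxy)-6-(1-ethoxyethoxy)cyclohexa-1,3-dien-1-yl]methyl benzoate
Conditions: BzCl (2.5 equiv), pyridine, 4-(dimethylamino)pyridine (0.1 equiv), CH2Cl2, 0 °C → rt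
Reagents that add atoms: benzoyl chloride, O=C(Cl)c1ccccc1
Why: Nucleophile-catalysed acylation esterifies the two free hydroxyls O5 and O7 in one operation with O6 blocked, so no regioselectivity is asked of the reagent.

**Step 12**
Reactants: 15 [(5R,6R)-5-(benzoyloxy)-6-(1-ethoxyethoxy)cyclohexa-1,3-dien-1-yl]methyl benzoate
Product: 16 [(5R,6R)-5-(benzoyloxy)-6-hydroxycyclohexa-1,3-dien-1-yl]methyl benzoate (CNP0113836.1)
Conditions: pyridinium p-toluenesulfonate (0.2 equiv), MeOH, 0 °C → rt
Reagents that add atoms: none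
Why: Acid-catalysed transacetalisation with methanol removes the 1-ethoxyethyl group under conditions too mild for benzoate migration, for ionisation of the C5 allylic benzoate or for dehydration to an arene.

**Compound list**
1 | 3,4-di-O-acetyl-L-arabinal, (3S,4R)-3,4-dihydro-2H-pyran-3,4-diyl diacetate | O1C=C[C@@H](OC(C)=O)[C@@H](OC(C)=O)C1 | starting material
2 | (3R)-3,6-dihydro-2H-pyran-3-yl acetate | C1C=C[C@@H](OC(C)=O)CO1 | intermediate
3 | (3R)-3,6-dihydro-2H-pyran-3-ol | C1C=C[C@@H](O)CO1 | intermediate
4 | (3R)-3-[(triisopropylsilyl)oxy]-3,6-dihydro-2H-pyran | C1C=C[C@@H](O[Si](C(C)C)(C(C)C)C(C)C)CO1 | intermediate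
5 | (2R,3Z)-5-bromo-2-[(triisopropylsilyl)oxy]pent-3-en-1-yl dimethylborinate | BrC/C=C\[C@@H](O[Si](C(C)C)(C(C)C)C(C)C)COB(C)C | intermediate
6 | (2R,3Z)-5-bromo-2-[(triisopropylsilyl)oxy]pent-3-en-1-ol | BrC/C=C\[C@@H](O[Si](C(C)C)(C(C)C)C(C)C)CO | intermediate
7 | (2R,3Z)-5-bromo-2-[(triisopropylsilyl)oxy]pent-3-enal | BrC/C=C\[C@@H](O[Si](C(C)C)(C(C)C)C(C)C)C=O | intermediate
8 | methyl 2-(phenylsulfonyl)acetate | COC(=O)CS(=O)(=O)c1ccccc1 | starting material
9 | methyl (4Z,6R)-7-oxo-2-(phenylsulfonyl)-6-[(triisopropylsilyl)oxy]hept-4-enoate (C2 epimers) | COC(=O)C(S(=O)(=O)c1ccccc1)C/C=C\[C@@H](O[Si](C(C)C)(C(C)C)C(C)C)C=O | intermediate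
10 | methyl (5R,6S)-6-hydroxy-1-(phenylsulfonyl)-5-[(triisopropylsilyl)oxy]cyclohex-3-ene-1-carboxylate (C1 epimers) | COC(=O)C1(S(=O)(=O)c2ccccc2)CC=C[C@@H](O[Si](C(C)C)(C(C)C)C(C)C)[C@@H]1O | intermediate
11 | methyl (5R,6S)-6-(1-ethoxyethoxy)-1-(phenylsulfonyl)-5-[(triisopropylsilyl)oxy]cyclohex-3-ene-1-carboxylate | COC(=O)C1(S(=O)(=O)c2ccccc2)CC=C[C@@H](O[Si](C(C)C)(C(C)C)C(C)C)[C@@H]1OC(C)OCC | intermediate
12 | methyl (5R,6R)-6-(1-ethoxyethoxy)-5-[(triisopropylsilyl)oxy]cyclohexa-1,3-diene-1-carboxylate | COC(=O)C1=CC=C[C@@H](O[Si](C(C)C)(C(C)C)C(C)C)[C@@H]1OC(C)OCC | intermediate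
13 | {(5R,6R)-6-(1-ethoxyethoxy)-5-[(triisopropylsilyl)oxy]cyclohexa-1,3-dien-1-yl}methanol | OCC1=CC=C[C@@H](O[Si](C(C)C)(C(C)C)C(C)C)[C@@H]1OC(C)OCC | intermediate
14 | [(5R,6R)-6-(1-ethoxyethoxy)-5-hydroxycyclohexa-1,3-dien-1-yl]methanol | OCC1=CC=C[C@@H](O)[C@@H]1OC(C)OCC | intermediate
15 | [(5R,6R)-5-(benzoyloxy)-6-(1-ethoxyethoxy)cyclohexa-1,3-dien-1-yl]methyl benzoate | O=C(OCC1=CC=C[C@@H](OC(=O)c2ccccc2)[C@@H]1OC(C)OCC)c1ccccc1 | intermediate
16 | [(5R,6R)-5-(benzoyloxy)-6-hydroxycyclohexa-1,3-dien-1-yl]methyl benzoate | O=C(OCC1=CC=C[C@@H](OC(=O)c2ccccc2)[C@@H]1O)c1ccccc1 | target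

Total step count: 12. Longest linear sequence: 12 steps (1 → 16).

**Steps most likely to fail**

Step 6 (key step).
- What may go wrong: enolisation of the aldehyde may come before alkylation, leading to epimerisation at C5 or 1,4-loss of HBr. The equilibrium may also give incomplete trans selectivity at C6.
- A C6 epimer can be returned to the equilibrium by renewed exposure to carbonate.
- Fallback, from 6 and 8, back at 10: the two bonds are made separately, so that no bromo aldehyde ever meets base.
  - The sodium salt of 8 (NaH, THF/DMF, 0 °C) is alkylated with bromo alcohol 6. This gives methyl (4Z,6R)-7-hydroxy-2-(phenylsulfonyl)-6-[(triisopropylsilyl)oxy]hept-4-enoate F1.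
  - Dess–Martin oxidation of the primary alcohol gives 9, now isolated.
  - A separate intramolecular aldol with catalytic DBU in CH2Cl2 at 0 °C closes 9 to 10.

Step 8.
- What may go wrong: anti elimination may be slow from the C1 epimer whose sulfonyl group sits equatorial. Under forcing, the diene ester may aromatise by base-induced loss of the O6 substituent.
- Fallback, from 11, back at 12: the sulfone is removed reductively and the double bond is made by a syn elimination that does not depend on the C1 configuration.
  - Aluminium amalgam (Al/Hg) in aqueous THF gives methyl (5R,6R)-6-(1-ethoxyethoxy)-5-[(triisopropylsilyl)oxy]cyclohex-3-ene-1-carboxylate F2.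
  - Enolisation with lithium diisopropylamide (iPr2NLi) at −78 °C and trapping with PhSeBr gives methyl (5R,6S)-6-(1-ethoxyethoxy)-1-(phenylselanyl)-5-[(triisopropylsilyl)oxy]cyclohex-3-ene-1-carboxylate F3.
  - H2O2 with pyridine in CH2Cl2 at 0 °C gives the selenoxide methyl (5R,6S)-6-(1-ethoxyethoxy)-1-(phenylseleninyl)-5-[(triisopropylsilyl)oxy]cyclohex-3-ene-1-carboxylate F4.
  - F4 eliminates towards C2, away from oxygen-bearing C6, to give 12.

Step 4.
- What may go wrong: the boron halide may attack the allylic silyl ether. The allylic bromide may drift from Z to E through reversible SN2' attack of bromide. The bromo alcohol may re-close during work-up.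
- Fallback, from 4, back at 6: the allylic C–O bond is broken by oxidation and reduction instead of by a Lewis acid.
  - Allylic methylene oxidation of 4 with pyridinium chlorochromate (C5H5NH[CrO3Cl]) in refluxing CH2Cl2 gives (5R)-5-[(triisopropylsilyl)oxy]-5,6-dihydro-2H-pyran-2-one F5.
  - Excess iBu2AlH (CH2Cl2, −78 → 0 °C) reduces the lactone to (2Z,4R)-4-[(triisopropylsilyl)oxy]pent-2-ene-1,5-diol F6.
  - Corey–Kim bromination (N-bromosuccinimide, Me2S, CH2Cl2, −20 → 0 °C) converts only the allylic hydroxyl into the bromide. The saturated primary alcohol is returned on aqueous work-up, which gives 6.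

**Further compounds**
F1 | step 6 | methyl (4Z,6R)-7-hydroxy-2-(phenylsulfonyl)-6-[(triisopropylsilyl)oxy]hept-4-enoate | COC(=O)C(S(=O)(=O)c1ccccc1)C/C=C\[C@@H](O[Si](C(C)C)(C(C)C)C(C)C)CO
F2 | step 8 | methyl (5R,6R)-6-(1-ethoxyethoxy)-5-[(triisopropylsilyl)oxy]cyclohex-3-ene-1-carboxylate | COC(=O)C1CC=C[C@@H](O[Si](C(C)C)(C(C)C)C(C)C)[C@@H]1OC(C)OCC
F3 | step 8 | methyl (5R,6S)-6-(1-ethoxyethoxy)-1-(phenylselanyl)-5-[(triisopropylsilyl)oxy]cyclohex-3-ene-1-carboxylate | COC(=O)C1([Se]c2ccccc2)CC=C[C@@H](O[Si](C(C)C)(C(C)C)C(C)C)[C@@H]1OC(C)OCC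
F4 | step 8 | methyl (5R,6S)-6-(1-ethoxyethoxy)-1-(phenylseleninyl)-5-[(triisopropylsilyl)oxy]cyclohex-3-ene-1-carboxylate | COC(=O)C1([Se](=O)c2ccccc2)CC=C[C@@H](O[Si](C(C)C)(C(C)C)C(C)C)[C@@H]1OC(C)OCC
F5 | step 4 | (5R)-5-[(triisopropylsilyl)oxy]-5,6-dihydro-2H-pyran-2-one | O=C1C=C[C@@H](O[Si](C(C)C)(C(C)C)C(C)C)CO1
F6 | step 4 | (2Z,4R)-4-[(triisopropylsilyl)oxy]pent-2-ene-1,5-diol | OC/C=C\[C@@H](O[Si](C(C)C)(C(C)C)C(C)C)CO
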